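Readings and results were computed for an exercise; noise was put on by code.

The amounts came first: the flask held 0.10 M of starting material and 0.200 M of partner, and Friday's run was this same flask, followed as far as 40.0 min.

all flasks: starting material 0.10 M

|  | partner | remark | time |
|---|---|---|---|
| Friday's | 0.20 M | the very flask that is asked about, followed so far |  |
| flask | 0.200 M |  | 2.0 h |

Friday's run (percent of the starting material charged)

| time / min | starting material / % | mono adduct / % |
|---|---|---|
| 3.00 | 72.2 | 9.6 |
| 5.00 | 60.1 | 14.1 |
| 8.00 | 46.5 | 18.5 |
| 12.0 | 34.6 | 22.2 |
| 20.0 | 22.7 | 25.5 |
| 40.0 | 9.8 | 26.4 |

(standard deviation of a reading: 0.3 percentage points)



- amount of starting material at 2.0 h, in percent of the starting material charged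
- amount of mono adduct at 2.0 h, in percent of the starting material charged
- amount of other mono adduct at 2.0 h, in percent of the starting material charged
- amount of double product at 2.0 h, in percent of the starting material charged

I went through the given numbers for what I had to know well. The scatter of 0.3 percentage points I could live with, set beside a mono adduct reading of 26.4%. The time worried me little: Friday's starting material already stood at 9.8% at 40.0 min, and the asked time was 3.00 times as long. The two charges I wanted exact, since a slip in either shifts their ratio. Each starting material needs two of partner on its way to double product, so I took [partner] charged over two times [starting material] charged, which came to 1.00 for this flask; that ratio is what I call the cover. By this count, which takes in the two steps and no other use of partner, above one there is partner to spare, and below one partner is the limiting reagent. This flask sat on the crossing, so I expected no spare partner for the tail, though that gave me no yields.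

The forecast gave 1.7% starting material, 23.5% mono adduct, 0.4% other mono adduct and 74.4% double product, holding that “the other mono adduct converts quickly to double product”.

The flask gave 2.53% starting material, 19.6% mono adduct, 5.36% other mono adduct and 58.7% double product.

    starting material + partner → mono adduct (k = 0.210 M⁻¹ min⁻¹)
    starting material + partner → other mono adduct (k = 0.390 M⁻¹ min⁻¹)
    partner + mono adduct → double product (k = 0.00540 M⁻¹ min⁻¹)
    partner + other mono adduct → double product (k = 0.640 M⁻¹ min⁻¹)
    partner → decomposed reagent (k = 0.00420 min⁻¹)
    mono adduct → over-reaction product (k = 0.00500 min⁻¹)

Double product stood lower than the forecast's figure, and at 2.00 h this flask held 13.8% of over-reaction product. A neighbour flask charged with 0.25 M of starting material had a cover of 0.400, below one, and at 2.00 h that neighbour had 0% of its partner charge left and 39.1% of its starting material.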